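**Retrosynthetic overview**

- The route rests on the C7≡C8 triple bond on ring A (the hydroxylated ring) conjugated to the trisubstituted C9(CH3)=C10 alkene. This 9E enyne is the formal adduct of a ring A ethynyl C–H bond across the triple bond of a but-2-ynoate, with C11 arriving as the ester carbon.
- Disconnections, latest first: C15=C15' (Wittig, C20 aldehyde of ring A plus C20 phosphonium salt of ring B); C11=C12 and C11'=C12' (Horner–Wadsworth–Emmons with a C5 phosphonocrotonate); C9'=C10' (Horner–Wadsworth–Emmons on (R)-α-ionone); C8–C9 (Pd-catalysed hydroalkynylation); C6–C7 (Sonogashira coupling on an enol triflate).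
- No ring is formed. Ring A with its C3 stereocentre comes from (4R,6R)-4-hydroxy-2,2,6-trimethylcyclohexanone, and ring B with its C6' stereocentre comes from (R)-α-ionone.

Key step: step 5

Assumption: (R)-α-ionone and the (4R,6R)-hydroxy ketone are used enantiomerically pure, and all enyne and polyene intermediates are handled under argon in the dark, because light, iodine or prolonged heating would equilibrate the 9E enyne towards 9Z.

**Route**

Step 1
Reactants: 1 (4R,6R)-4-hydroxy-2,2,6-trimethylcyclohexan-1-one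
Product: 2 (4R,6R)-4-{[tert-butyl(dimethyl)silyl]oxy}-2,2,6-trimethylcyclohexan-1-one
Conditions: TBSCl, imidazole, DMF, rt
Reagents that add atoms: tert-butyldimethylsilyl chloride, CC(C)(C)[Si](C)(C)Cl
Why: Imidazole-promoted silyl ether formation on an unhindered secondary alcohol should be clean and leaves both stereocentres untouched.

Step 2
Reactants: 2 (4R,6R)-4-{[tert-butyl(dimethyl)silyl]oxy}-2,2,6-trimethylcyclohexan-1-one
Product: 4 (4R)-4-{[tert-butyl(dimethyl)silyl]oxy}-2,6,6-trimethylcyclohex-1-en-1-yl trifluoromethanesulfonate, via lithium enolate 3 (not isolated)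
Conditions: LiN(i-Pr)2, THF, −78 °C → 0 °C; then PhNTf2, −78 °C → rt
Reagents that add atoms: N-phenylbis(trifluoromethanesulfonimide), O=S(=O)(N(c1ccccc1)S(=O)(=O)C(F)(F)F)C(F)(F)F
Why: Enolate formation and O-triflation should give a single enol triflate because the ketone has only one α-hydrogen (the other α-carbon is quaternary); the methyl-bearing stereocentre is erased on purpose and the silyloxy carbon (carotenoid C3) is not involved.

Step 3
Reactants: 4 (4R)-4-{[tert-butyl(dimethyl)silyl]oxy}-2,6,6-trimethylcyclohex-1-en-1-yl trifluoromethanesulfonate; 5 ethynyltrimethylsilane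
Product: 6 tert-butyl(dimethyl){[(1R)-3,5,5-trimethyl-4-[(trimethylsilyl)ethynyl]cyclohex-3-en-1-yl]oxy}silane
Conditions: PdCl2(PPh3)2 (cat.), CuI (cat.), Et3N, DMF, 45 °C (sealed vessel)
Reagents that add atoms: none
Why: Sonogashira coupling of alkenyl triflates tolerates the fully substituted 2,6,6-trimethylcyclohexenyl position and should form the C6–C7 bond without touching the silyl ether.

Step 4
Reactants: 6 tert-butyl(dimethyl){[(1R)-3,5,5-trimethyl-4-[(trimethylsilyl)ethynyl]cyclohex-3-en-1-yl]oxy}silane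
Product: 7 (R)-tert-butyl[(4-ethynyl-3,5,5-trimethylcyclohex-3-en-1-yl)oxy]dimethylsilane
Conditions: K2CO3 (cat.), MeOH, rt
Reagents that add atoms: none
Why: Methanolysis (protodesilylation) of the C(sp)–SiMe3 bond is fast under mild carbonate conditions that leave the secondary tert-butyldimethylsilyl ether intact.

Step 5
Reactants: 7 (R)-tert-butyl[(4-ethynyl-3,5,5-trimethylcyclohex-3-en-1-yl)oxy]dimethylsilane; 8 ethyl but-2-ynoate
Product: 9 ethyl (2E)-5-[(4R)-4-{[tert-butyl(dimethyl)silyl]oxy}-2,6,6-trimethylcyclohex-1-en-1-yl]-3-methylpent-2-en-4-ynoate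
Conditions: Pd(OAc)2 (3 mol %), tris(2,6-dimethoxyphenyl)phosphine (3 mol %), benzene, rt; 7 added slowly to 8 (1.2 equiv)
Reagents that add atoms: none
Why: Pd(OAc)2 with the bulky, electron-rich phosphine should convert the terminal C–H bond of 7 into a divalent palladium acetylide (acetate as base), which carbopalladates the coordinated ynoate syn, placing the alkynyl group on the methyl-bearing β-carbon (C9) and palladium on the α-carbon (C10). Protonolysis of the alkenyl–palladium bond with retention then releases the ynenoate and regenerates the acetylide. The closest known reaction type is the Pd(OAc)2/triarylphosphine-catalysed head-to-tail cross-addition of terminal donor alkynes to alkynoate acceptors giving (E)-2-en-4-ynoates. No ring closes and no stereocentre is created; syn addition places the alkynyl group trans to the ester, which is the 9E geometry of the target, and the remote C3 silyl ether is untouched at rt under neutral conditions. The step needs cross-addition over self-addition of 7 and alkynyl delivery to the β-carbon: the first is secured by the much higher acceptor reactivity of the ynoate, slow addition of 7, and the poor acceptor character of the fully substituted enyne in 7 and 9, and the second by the polarisation of the ynoate. The hindered C6 position is not involved, since 7 reacts only through its unhindered terminal C–H bond.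

Step 6
Reactants: 9 ethyl (2E)-5-[(4R)-4-{[tert-butyl(dimethyl)silyl]oxy}-2,6,6-trimethylcyclohex-1-en-1-yl]-3-methylpent-2-en-4-ynoate
Product: 10 (2E)-5-[(4R)-4-{[tert-butyl(dimethyl)silyl]oxy}-2,6,6-trimethylcyclohex-1-en-1-yl]-3-methylpent-2-en-4-yn-1-ol
Conditions: i-Bu2AlH, CH2Cl2, −78 °C; aq. potassium sodium tartrate
Reagents that add atoms: none
Why: i-Bu2AlH reduces conjugated esters 1,2 to allylic alcohols at low temperature without touching the enyne, the alkene geometry or the silyl ether.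

Step 7
Reactants: 10 (2E)-5-[(4R)-4-{[tert-butyl(dimethyl)silyl]oxy}-2,6,6-trimethylcyclohex-1-en-1-yl]-3-methylpent-2-en-4-yn-1-ol
Product: 11 (2E)-5-[(4R)-4-{[tert-butyl(dimethyl)silyl]oxy}-2,6,6-trimethylcyclohex-1-en-1-yl]-3-methylpent-2-en-4-ynal
Conditions: MnO2, CH2Cl2, rt, dark
Reagents that add atoms: none
Why: MnO2 oxidation is selective for allylic alcohols and its neutral, heterogeneous conditions should preserve the 9E geometry of the C15 ynenal.

Step 8
Reactants: 11 (2E)-5-[(4R)-4-{[tert-butyl(dimethyl)silyl]oxy}-2,6,6-trimethylcyclohex-1-en-1-yl]-3-methylpent-2-en-4-ynal; 12 ethyl (2E)-4-(diethoxyphosphoryl)-3-methylbut-2-enoate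
Product: 14 ethyl (2E,4E,6E)-9-[(4R)-4-{[tert-butyl(dimethyl)silyl]oxy}-2,6,6-trimethylcyclohex-1-en-1-yl]-3,7-dimethylnona-2,4,6-trien-8-ynoate, via lithiated phosphonocrotonate 13 (not isolated)
Conditions: 12, n-BuLi, THF/DMPU, −78 °C; then 11, −78 °C → 0 °C
Reagents that add atoms: none
Why: The Horner–Wadsworth–Emmons reaction of the stabilised allylic phosphonate anion with an enal should form the C11=C12 bond E-selectively at low temperature, which protects the sensitive ynenal; any 13Z isomer arising from the reagent is expected to be separable by chromatography.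

Step 9
Reactants: 14 ethyl (2E,4E,6E)-9-[(4R)-4-{[tert-butyl(dimethyl)silyl]oxy}-2,6,6-trimethylcyclohex-1-en-1-yl]-3,7-dimethylnona-2,4,6-trien-8-ynoate
Product: 15 (2E,4E,6E)-9-[(4R)-4-{[tert-butyl(dimethyl)silyl]oxy}-2,6,6-trimethylcyclohex-1-en-1-yl]-3,7-dimethylnona-2,4,6-trien-8-yn-1-ol
Conditions: i-Bu2AlH, CH2Cl2, −78 °C; aq. potassium sodium tartrate
Reagents that add atoms: none
Why: 1,2-Reduction of the trienoate by i-Bu2AlH is the standard retinoid ester-to-alcohol conversion and is compatible with the enyne and the silyl ether.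

Step 10
Reactants: 15 (2E,4E,6E)-9-[(4R)-4-{[tert-butyl(dimethyl)silyl]oxy}-2,6,6-trimethylcyclohex-1-en-1-yl]-3,7-dimethylnona-2,4,6-trien-8-yn-1-ol
Product: 16 (2E,4E,6E)-9-[(4R)-4-{[tert-butyl(dimethyl)silyl]oxy}-2,6,6-trimethylcyclohex-1-en-1-yl]-3,7-dimethylnona-2,4,6-trien-8-ynal
Conditions: MnO2, CH2Cl2, rt, dark
Reagents that add atoms: none
Why: MnO2 oxidation of the polyenylic alcohol (the retinol-to-retinal type conversion) should give the C20 aldehyde without isomerisation.

Step 11
Reactants: 17 (R)-α-ionone, (3E)-4-[(1R)-2,6,6-trimethylcyclohex-2-en-1-yl]but-3-en-2-one; 18 triethyl phosphonoacetate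
Product: 20 ethyl (2E,4E)-3-methyl-5-[(1R)-2,6,6-trimethylcyclohex-2-en-1-yl]penta-2,4-dienoate, via sodiated phosphonoacetate 19 (not isolated)
Conditions: 18, NaH, THF, 0 °C; then 17, rt → 45 °C
Reagents that add atoms: none
Why: The Horner–Wadsworth–Emmons olefination of ionones forms the C9'=C10' bond with a preference for E (the Z isomer to be removed by chromatography), and the preformed phosphonate anion is too weak a base to deprotonate C6', so the stereocentre should be retained.

Step 12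
Reactants: 20 ethyl (2E,4E)-3-methyl-5-[(1R)-2,6,6-trimethylcyclohex-2-en-1-yl]penta-2,4-dienoate
Product: 21 (2E,4E)-3-methyl-5-[(1R)-2,6,6-trimethylcyclohex-2-en-1-yl]penta-2,4-dien-1-ol
Conditions: i-Bu2AlH, CH2Cl2, −78 °C; aq. potassium sodium tartrate
Reagents that add atoms: none
Why: i-Bu2AlH reduces the dienoate 1,2 to the allylic alcohol without affecting the ring B alkene or C6'.

Step 13
Reactants: 21 (2E,4E)-3-methyl-5-[(1R)-2,6,6-trimethylcyclohex-2-en-1-yl]penta-2,4-dien-1-ol
Product: 22 (2E,4E)-3-methyl-5-[(1R)-2,6,6-trimethylcyclohex-2-en-1-yl]penta-2,4-dienal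
Conditions: MnO2, CH2Cl2, rt
Reagents that add atoms: none
Why: Selective allylic oxidation with MnO2 under neutral conditions avoids acid- or base-mediated migration of the ring B double bond into conjugation.

Step 14
Reactants: 22 (2E,4E)-3-methyl-5-[(1R)-2,6,6-trimethylcyclohex-2-en-1-yl]penta-2,4-dienal; 12 ethyl (2E)-4-(diethoxyphosphoryl)-3-methylbut-2-enoate
Product: 24 ethyl (2E,4E,6E,8E)-3,7-dimethyl-9-[(1R)-2,6,6-trimethylcyclohex-2-en-1-yl]nona-2,4,6,8-tetraenoate, via sodiated phosphonocrotonate 23 (not isolated)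
Conditions: 12, NaH, THF, 0 °C; then 22, −20 °C → rt
Reagents that add atoms: none
Why: The Horner–Wadsworth–Emmons chain extension of a C15 dienal with the sodium salt of the C5 phosphonate is the classical retinoate construction and should form C11'=C12' E-selectively, the aldehyde being added only after the anion is fully formed so that no free hydride or stronger base reaches C6'.

Step 15
Reactants: 24 ethyl (2E,4E,6E,8E)-3,7-dimethyl-9-[(1R)-2,6,6-trimethylcyclohex-2-en-1-yl]nona-2,4,6,8-tetraenoate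
Product: 25 (2E,4E,6E,8E)-3,7-dimethyl-9-[(1R)-2,6,6-trimethylcyclohex-2-en-1-yl]nona-2,4,6,8-tetraen-1-ol, (R)-α-retinol
Conditions: i-Bu2AlH, CH2Cl2, −78 °C; aq. potassium sodium tartrate
Reagents that add atoms: none
Why: i-Bu2AlH reduction of the tetraenoate to the primary allylic alcohol is standard retinoid chemistry and does not touch C6'.

Step 16
Reactants: 25 (2E,4E,6E,8E)-3,7-dimethyl-9-[(1R)-2,6,6-trimethylcyclohex-2-en-1-yl]nona-2,4,6,8-tetraen-1-ol
Product: 26 [(2E,4E,6E,8E)-3,7-dimethyl-9-[(1R)-2,6,6-trimethylcyclohex-2-en-1-yl]nona-2,4,6,8-tetraen-1-yl]triphenylphosphonium bromide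
Conditions: PPh3·HBr, MeOH, rt, dark
Reagents that add atoms: triphenylphosphine hydrobromide, [Br-].[PH+](c1ccccc1)(c1ccccc1)c1ccccc1
Why: Acid-promoted allylic substitution of the polyenylic alcohol by triphenylphosphine (the retinyl phosphonium salt formation) traps the delocalised cation at its terminal carbon as the thermodynamically preferred all-E salt, fast enough to outrun proton loss from C6'.

Step 17
Reactants: 26 [(2E,4E,6E,8E)-3,7-dimethyl-9-[(1R)-2,6,6-trimethylcyclohex-2-en-1-yl]nona-2,4,6,8-tetraen-1-yl]triphenylphosphonium bromide; 16 (2E,4E,6E)-9-[(4R)-4-{[tert-butyl(dimethyl)silyl]oxy}-2,6,6-trimethylcyclohex-1-en-1-yl]-3,7-dimethylnona-2,4,6-trien-8-ynal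
Product: 28 (3R,6'R)-3-{[tert-butyl(dimethyl)silyl]oxy}-7,8-didehydro-β,ε-carotene (all-E), via phosphonium ylide 27 (not isolated)
Conditions: NaOMe, MeOH/CH2Cl2, 0 °C → rt, dark, Ar
Reagents that add atoms: none
Why: The Wittig reaction of a polyenyl triphenylphosphonium ylide with a polyenal is the classical C20 + C20 carotenoid union and forms the central C15=C15' bond mainly E; the minor 15Z isomer should be removed by chromatography and crystallisation, not by iodine or thermal equilibration, so that the 9E enyne is kept.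

Step 18
Reactants: 28 (3R,6'R)-3-{[tert-butyl(dimethyl)silyl]oxy}-7,8-didehydro-β,ε-carotene
Product: 29 (3R,6'R)-7,8-didehydro-β,ε-caroten-3-ol (all-E), the target CNP0322200.1
Conditions: Bu4NF, THF, 0 °C → rt, dark
Reagents that add atoms: none
Why: Fluoride-induced cleavage of the secondary silyl ether is mild enough for carotenoid polyenes and does not affect C3, C6' or the alkene geometries.

**Compound list**

1 | (4R,6R)-4-hydroxy-2,2,6-trimethylcyclohexan-1-one | O=C1[C@H](C)C[C@@H](O)CC1(C)C | starting material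
2 | (4R,6R)-4-{[tert-butyl(dimethyl)silyl]oxy}-2,2,6-trimethylcyclohexan-1-one | O=C1[C@H](C)C[C@@H](O[Si](C)(C)C(C)(C)C)CC1(C)C | intermediate
3 | lithium enolate of 2, lithium (4R)-4-{[tert-butyl(dimethyl)silyl]oxy}-2,6,6-trimethylcyclohex-1-en-1-olate | [Li+].[O-]C1=C(C)C[C@@H](O[Si](C)(C)C(C)(C)C)CC1(C)C | intermediate
4 | (4R)-4-{[tert-butyl(dimethyl)silyl]oxy}-2,6,6-trimethylcyclohex-1-en-1-yl trifluoromethanesulfonate | O=S(=O)(OC1=C(C)C[C@@H](O[Si](C)(C)C(C)(C)C)CC1(C)C)C(F)(F)F | intermediate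
5 | ethynyltrimethylsilane | C#C[Si](C)(C)C | starting material
6 | tert-butyl(dimethyl){[(1R)-3,5,5-trimethyl-4-[(trimethylsilyl)ethynyl]cyclohex-3-en-1-yl]oxy}silane | C[Si](C)(C)C#CC1=C(C)C[C@@H](O[Si](C)(C)C(C)(C)C)CC1(C)C | intermediate
7 | (R)-tert-butyl[(4-ethynyl-3,5,5-trimethylcyclohex-3-en-1-yl)oxy]dimethylsilane | C#CC1=C(C)C[C@@H](O[Si](C)(C)C(C)(C)C)CC1(C)C | intermediate
8 | ethyl but-2-ynoate | CC#CC(=O)OCC | starting material
9 | ethyl (2E)-5-[(4R)-4-{[tert-butyl(dimethyl)silyl]oxy}-2,6,6-trimethylcyclohex-1-en-1-yl]-3-methylpent-2-en-4-ynoate | CCOC(=O)/C=C(\C)C#CC1=C(C)C[C@@H](O[Si](C)(C)C(C)(C)C)CC1(C)C | intermediate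
10 | (2E)-5-[(4R)-4-{[tert-butyl(dimethyl)silyl]oxy}-2,6,6-trimethylcyclohex-1-en-1-yl]-3-methylpent-2-en-4-yn-1-ol | OC/C=C(\C)C#CC1=C(C)C[C@@H](O[Si](C)(C)C(C)(C)C)CC1(C)C | intermediate
11 | (2E)-5-[(4R)-4-{[tert-butyl(dimethyl)silyl]oxy}-2,6,6-trimethylcyclohex-1-en-1-yl]-3-methylpent-2-en-4-ynal | O=C/C=C(\C)C#CC1=C(C)C[C@@H](O[Si](C)(C)C(C)(C)C)CC1(C)C | intermediate
12 | ethyl (2E)-4-(diethoxyphosphoryl)-3-methylbut-2-enoate (triethyl 3-methyl-4-phosphonocrotonate) | CCOC(=O)/C=C(\C)CP(=O)(OCC)OCC | starting material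
13 | lithiated phosphonocrotonate from 12 (lithium salt of the C4 carbanion) | [Li+].CCOC(=O)/C=C(\C)[CH-]P(=O)(OCC)OCC | intermediate
14 | ethyl (2E,4E,6E)-9-[(4R)-4-{[tert-butyl(dimethyl)silyl]oxy}-2,6,6-trimethylcyclohex-1-en-1-yl]-3,7-dimethylnona-2,4,6-trien-8-ynoate | CCOC(=O)/C=C(C)/C=C/C=C(\C)C#CC1=C(C)C[C@@H](O[Si](C)(C)C(C)(C)C)CC1(C)C | intermediate
15 | (2E,4E,6E)-9-[(4R)-4-{[tert-butyl(dimethyl)silyl]oxy}-2,6,6-trimethylcyclohex-1-en-1-yl]-3,7-dimethylnona-2,4,6-trien-8-yn-1-ol | OC/C=C(C)/C=C/C=C(\C)C#CC1=C(C)C[C@@H](O[Si](C)(C)C(C)(C)C)CC1(C)C | intermediate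
16 | (2E,4E,6E)-9-[(4R)-4-{[tert-butyl(dimethyl)silyl]oxy}-2,6,6-trimethylcyclohex-1-en-1-yl]-3,7-dimethylnona-2,4,6-trien-8-ynal | O=C/C=C(C)/C=C/C=C(\C)C#CC1=C(C)C[C@@H](O[Si](C)(C)C(C)(C)C)CC1(C)C | intermediate
17 | (R)-α-ionone, (3E)-4-[(1R)-2,6,6-trimethylcyclohex-2-en-1-yl]but-3-en-2-one | CC1=CCCC(C)(C)[C@H]1/C=C/C(C)=O | starting material
18 | triethyl phosphonoacetate | CCOC(=O)CP(=O)(OCC)OCC | starting material
19 | sodiated phosphonoacetate from 18 (sodium salt of the carbanion) | [Na+].CCOC(=O)[CH-]P(=O)(OCC)OCC | intermediate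
20 | ethyl (2E,4E)-3-methyl-5-[(1R)-2,6,6-trimethylcyclohex-2-en-1-yl]penta-2,4-dienoate | CC1=CCCC(C)(C)[C@H]1/C=C/C(C)=C/C(=O)OCC | intermediate
21 | (2E,4E)-3-methyl-5-[(1R)-2,6,6-trimethylcyclohex-2-en-1-yl]penta-2,4-dien-1-ol | CC1=CCCC(C)(C)[C@H]1/C=C/C(C)=C/CO | intermediate
22 | (2E,4E)-3-methyl-5-[(1R)-2,6,6-trimethylcyclohex-2-en-1-yl]penta-2,4-dienal | CC1=CCCC(C)(C)[C@H]1/C=C/C(C)=C/C=O | intermediate
23 | sodiated phosphonocrotonate from 12 (sodium salt of the C4 carbanion) | [Na+].CCOC(=O)/C=C(\C)[CH-]P(=O)(OCC)OCC | intermediate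
24 | ethyl (2E,4E,6E,8E)-3,7-dimethyl-9-[(1R)-2,6,6-trimethylcyclohex-2-en-1-yl]nona-2,4,6,8-tetraenoate | CC1=CCCC(C)(C)[C@H]1/C=C/C(C)=C/C=C/C(C)=C/C(=O)OCC | intermediate
25 | (2E,4E,6E,8E)-3,7-dimethyl-9-[(1R)-2,6,6-trimethylcyclohex-2-en-1-yl]nona-2,4,6,8-tetraen-1-ol, (R)-α-retinol | CC1=CCCC(C)(C)[C@H]1/C=C/C(C)=C/C=C/C(C)=C/CO | intermediate
26 | [(2E,4E,6E,8E)-3,7-dimethyl-9-[(1R)-2,6,6-trimethylcyclohex-2-en-1-yl]nona-2,4,6,8-tetraen-1-yl]triphenylphosphonium bromide | CC1=CCCC(C)(C)[C@H]1/C=C/C(C)=C/C=C/C(C)=C/C[P+](c1ccccc1)(c1ccccc1)c1ccccc1.[Br-] | intermediate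
27 | phosphonium ylide from 26 (triphenylphosphoranylidene form) | CC1=CCCC(C)(C)[C@H]1/C=C/C(C)=C/C=C/C(C)=C/C=P(c1ccccc1)(c1ccccc1)c1ccccc1 | intermediate
28 | (3R,6'R)-3-{[tert-butyl(dimethyl)silyl]oxy}-7,8-didehydro-β,ε-carotene (all-E) | CC1=CCCC(C)(C)[C@H]1/C=C/C(C)=C/C=C/C(C)=C/C=C/C=C(C)/C=C/C=C(\C)C#CC1=C(C)C[C@@H](O[Si](C)(C)C(C)(C)C)CC1(C)C | intermediate
29 | (3R,6'R)-7,8-didehydro-β,ε-caroten-3-ol (all-E), CNP0322200.1 | CC1=CCCC(C)(C)[C@H]1/C=C/C(C)=C/C=C/C(C)=C/C=C/C=C(C)/C=C/C=C(\C)C#CC1=C(C)C[C@@H](O)CC1(C)C | target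

**Step count and risks**

Total step count: 18 (steps 1–10 on the ring A branch, steps 11–16 on the ring B branch, steps 17 and 18 after union). Longest linear sequence: 12 steps (1 → 29 through steps 1–10, 17 and 18).

Steps most likely to fail:

1. Step 5. The hindered donor may add to the ynoate slowly, so that head-to-tail self-addition of the donor alkyne competes, and phosphine-mediated equilibration could erode the E geometry of the new alkene. The fallback sets out from 7 and returns at 9. Ethyl acetoacetate is converted with Tf2O and aqueous Me4NOH in hexane (E-selective enol triflation) into ethyl (2E)-3-{[(trifluoromethyl)sulfonyl]oxy}but-2-enoate F1. Sonogashira coupling of F1 with 7 (PdCl2(PPh3)2, CuI, Et3N, THF, rt) should give 9 with retention of the alkene geometry, so the 9E enyne is set by cross-coupling and not by hydroalkynylation.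

2. Step 17. The Wittig reaction may show poor E/Z control at the new C15=C15' bond, the long ylide may decompose, and attempts to correct the geometry may cause drift of the 9E enyne. The fallback reverses the polarity to a Horner–Wadsworth–Emmons union; it sets out from 15 and 25 and returns at 28. Alcohol 15 is converted with CBr4 and PPh3 in CH2Cl2 at −20 °C into the allylic bromide (2E,4E,6E)-1-bromo-9-[(4R)-4-{[tert-butyl(dimethyl)silyl]oxy}-2,6,6-trimethylcyclohex-1-en-1-yl]-3,7-dimethylnona-2,4,6-trien-8-yne F2. A Michaelis–Becker reaction with NaP(O)(OEt)2 in THF at 0 °C gives the diethyl phosphonate F3. In parallel, 25 is oxidised with MnO2 to (R)-α-retinal F4. Deprotonation of F3 with NaN(SiMe3)2 in THF at −78 °C and addition of F4 should give 28 with higher E selectivity at C15=C15'.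

3. Step 11. Olefination of the methyl ketone is slow and may be incompletely E-selective at C9'=C10', and long exposure to base could deprotonate the doubly allylic C6', eroding its configuration and moving the ring double bond into conjugation. The fallback is the classical C15 + C5 construction; it sets out from 17 and returns at 24. Addition of CH2=CHMgBr in THF at −20 °C gives (1E)-3-methyl-1-[(1R)-2,6,6-trimethylcyclohex-2-en-1-yl]penta-1,4-dien-3-ol F5 as a mixture of carbinol epimers, which is of no consequence. PPh3·HBr in MeOH converts F5 with allylic transposition into [(2E,4E)-3-methyl-5-[(1R)-2,6,6-trimethylcyclohex-2-en-1-yl]penta-2,4-dien-1-yl]triphenylphosphonium bromide F6. Wittig reaction of F6 with commercial ethyl (2E)-3-methyl-4-oxobut-2-enoate (NaOMe, CH2Cl2/MeOH), followed by iodine-catalysed equilibration of the new C11'=C12' bond, should give 24; equilibration is acceptable here because this fragment holds no enyne.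

**Further compounds**

F1 | step 5 | ethyl (2E)-3-{[(trifluoromethyl)sulfonyl]oxy}but-2-enoate | CCOC(=O)/C=C(\C)OS(=O)(=O)C(F)(F)F
F2 | step 17 | (2E,4E,6E)-1-bromo-9-[(4R)-4-{[tert-butyl(dimethyl)silyl]oxy}-2,6,6-trimethylcyclohex-1-en-1-yl]-3,7-dimethylnona-2,4,6-trien-8-yne | BrC/C=C(C)/C=C/C=C(\C)C#CC1=C(C)C[C@@H](O[Si](C)(C)C(C)(C)C)CC1(C)C
F3 | step 17 | diethyl [(2E,4E,6E)-9-[(4R)-4-{[tert-butyl(dimethyl)silyl]oxy}-2,6,6-trimethylcyclohex-1-en-1-yl]-3,7-dimethylnona-2,4,6-trien-8-yn-1-yl]phosphonate | CCOP(=O)(OCC)C/C=C(C)/C=C/C=C(\C)C#CC1=C(C)C[C@@H](O[Si](C)(C)C(C)(C)C)CC1(C)C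
F4 | step 17 | (2E,4E,6E,8E)-3,7-dimethyl-9-[(1R)-2,6,6-trimethylcyclohex-2-en-1-yl]nona-2,4,6,8-tetraenal, (R)-α-retinal | CC1=CCCC(C)(C)[C@H]1/C=C/C(C)=C/C=C/C(C)=C/C=O
F5 | step 11 | (1E)-3-methyl-1-[(1R)-2,6,6-trimethylcyclohex-2-en-1-yl]penta-1,4-dien-3-ol (mixture of carbinol epimers) | CC1=CCCC(C)(C)[C@H]1/C=C/C(C)(O)C=C
F6 | step 11 | [(2E,4E)-3-methyl-5-[(1R)-2,6,6-trimethylcyclohex-2-en-1-yl]penta-2,4-dien-1-yl]triphenylphosphonium bromide | CC1=CCCC(C)(C)[C@H]1/C=C/C(C)=C/C[P+](c1ccccc1)(c1ccccc1)c1ccccc1.[Br-]
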